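## Retrosynthetic overview

1. The target comes from its methyl ester, and that from one intramolecular Diels–Alder reaction of a linear (2E,4Z,6S,7E,9E,11E,13E)-hexaene ester (chain numbered C1 = carboxyl to C14 = CHPh). The diene is C7–C10, the dienophile C2=C3, and the new bonds are C3–C7 and C2–C10. The cyclopentene and the cyclohexene form together in this one step; C6 is the only stereocentre set beforehand.
2. The hexaene is never isolated. It is built in the flask by a C8–C9 hydrozirconation/Negishi union of a C1–C9 enyne ester with a C9–C14 phenyltrienyl iodide and cyclises on warming.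
3. The enyne ester comes from a stereoconvergent nickel-catalysed C5–C6 coupling of a (Z)-iododienoate with racemic 4-bromopent-2-yne, which sets C6.
4. The (Z)-iododienoate comes from propargyl alcohol and EtMgBr (anti-carbomagnesiation/iodination), then oxidation/Wittig. The trienyl iodide comes from cinnamylideneacetone (ketone to alkyne, then carboalumination/iodination).

Assumption: the indanyl-pybox antipode that gives (6R)-12 in step 4 is taken to be (3aS,8aR); if the first run shows the opposite sense, the other, equally available antipode is used with no other change.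

## Route

Step 1
Reactants: 1 prop-2-yn-1-ol; 2 ethylmagnesium bromide
Product: 4 (Z)-2-ethyl-3-iodoprop-2-en-1-ol, via cyclic alkenylmagnesium alkoxide 3 (not isolated)
Conditions: 2 (2.5 equiv), CuI (10 mol%), Et2O, −10 °C → rt; then I2, THF, −10 °C → rt
Reagents that add atoms: iodine, II
Why: Copper-catalysed anti-carbomagnesiation of the propargylic alkoxide (Duboudin reaction) puts ethyl on the internal carbon and magnesium on the terminal carbon, held cis to CH2O in a five-membered chelate, so iodinolysis with retention gives only the Z iodide (I cis to CH2OH) that later becomes the 4Z alkene; no stereocentre is formed.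

Step 2
Reactants: 4 (Z)-2-ethyl-3-iodoprop-2-en-1-ol; 5 methyl 2-(triphenylphosphoranylidene)propanoate
Product: 7 methyl (2E,4Z)-4-ethyl-5-iodo-2-methylpenta-2,4-dienoate, via Z-iodoenal 6 (not isolated)
Conditions: MnO2 (15 equiv), 5 (1.3 equiv), CH2Cl2, rt → 40 °C, dark, one pot
Reagents that add atoms: none
Why: In this tandem oxidation–Wittig olefination MnO2 oxidises the allylic alcohol and the stabilised α-branched ylide traps the sensitive Z-iodoenal as it forms, giving the E trisubstituted enoate while the Z vinyl iodide is untouched; no stereocentre is formed.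

Step 3
Reactants: 8 pent-3-yn-2-ol (racemic)
Product: 9 4-bromopent-2-yne (racemic)
Conditions: PBr3 (0.4 equiv), pyridine (0.1 equiv), Et2O, −20 → 0 °C
Reagents that add atoms: phosphorus tribromide, BrP(Br)Br
Why: Bromination of the secondary propargylic alcohol through its phosphite ester (SN2 displacement by bromide) is standard, and the racemate is wanted because the next step is stereoconvergent.

Step 4
Reactants: 7 methyl (2E,4Z)-4-ethyl-5-iodo-2-methylpenta-2,4-dienoate; 9 4-bromopent-2-yne (racemic)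
Product: 12 methyl (2E,4Z,6R)-4-ethyl-2,6-dimethylnona-2,4-dien-7-ynoate, via C5-alkenylmagnesium chloride 10 (not isolated), via C5-alkenylzinc chloride 11 (not isolated)
Conditions: 7, i-PrMgCl·LiCl, THF, −40 °C; ZnCl2, −40 → 0 °C; then NiCl2·glyme (5 mol%), (3aS,8aR)-indanyl-pybox (6.5 mol%), 9 (2 equiv), DME, −20 °C
Reagents that add atoms: none
Why: Proposed new method: iodine–magnesium exchange and transmetalation give the Z-alkenylzinc with retention, and the chiral NiCl2/pybox catalyst should couple it with both enantiomers of 9 by bromine abstraction to a planar propargylic radical that is captured by the chiral alkenylnickel complex and reductively eliminated at the propargylic (not allenic) terminus, so the ligand alone sets C6 as R with the 4Z geometry kept; the closest known reactions are the nickel/pybox stereoconvergent Negishi arylation of racemic secondary propargylic bromides and nickel-catalysed stereoconvergent Negishi alkenylations of other activated racemic secondary bromides.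

Step 5
Reactants: 13 (3E,5E)-6-phenylhexa-3,5-dien-2-one
Product: 15 [(1E,3E)-hexa-1,3-dien-5-yn-1-yl]benzene, via enol phosphate 14 (not isolated)
Conditions: LDA (1.05 equiv), THF, −78 °C; ClP(O)(OEt)2, −78 °C → rt; LDA (2.3 equiv), −78 °C → rt
Reagents that add atoms: none
Why: In Negishi's ketone-to-alkyne protocol the kinetic methyl enolate is O-phosphorylated and the 1,1-disubstituted enol phosphate undergoes LDA-induced β-elimination to the lithium acetylide, leaving the E,E-diene intact; no stereocentre is formed.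

Step 6
Reactants: 15 [(1E,3E)-hexa-1,3-dien-5-yn-1-yl]benzene
Product: 17 [(1E,3E,5E)-6-iodo-5-methylhexa-1,3,5-trien-1-yl]benzene, via alkenylalane 16 (not isolated)
Conditions: Me3Al (2.5 equiv), Cp2ZrCl2 (25 mol%), CH2Cl2, 0 °C → rt; then I2, THF, −30 → 0 °C, dark
Reagents that add atoms: trimethylaluminium, C[Al](C)C; iodine, II
Why: Zirconium-catalysed carboalumination (Negishi) adds methyl and aluminium syn across the terminal alkyne with methyl on the internal carbon, and iodinolysis with retention gives the E trisubstituted iodide (I trans to the dienyl chain); no stereocentre is formed.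

Step 7
Reactants: 12 methyl (2E,4Z,6R)-4-ethyl-2,6-dimethylnona-2,4-dien-7-ynoate; 17 [(1E,3E,5E)-6-iodo-5-methylhexa-1,3,5-trien-1-yl]benzene
Product: 21 methyl (1R,3aR,4R,5S,7aS)-3-ethyl-1,4,5,7-tetramethyl-5-[(1E,3E)-4-phenylbuta-1,3-dien-1-yl]-3a,4,5,7a-tetrahydro-1H-indene-4-carboxylate, via C8-alkenylzirconocene chloride 18 (not isolated), via C8-alkenylzinc chloride 19 (not isolated), via linear hexaene ester 20 (not isolated)
Conditions: 12, Cp2Zr(H)Cl (1.3 equiv), THF, 0 °C → rt; ZnCl2 (1.5 equiv), 0 °C; 17 (1.1 equiv), Pd(PPh3)4 (5 mol%), rt; then PhMe, BHT, 80–100 °C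
Reagents that add atoms: none
Why: Syn-hydrozirconation puts zirconium on the less hindered methyl-bearing alkyne carbon and the zinc-mediated Negishi coupling with 17 keeps both alkene geometries, giving the (2E,4Z,7E,9E,11E,13E)-hexaene 20, which then undergoes the intramolecular Diels–Alder reaction through the ester-endo, tether-anti transition state in which C6–H eclipses the C7=C8 bond to avoid A(1,3) strain with the C8 methyl, so the C6 stereocentre steers the tether to one diene face (setting C7a and C3a, trans ring fusion) and the E dienophile and E,E diene geometries place the two methyls cis and the ester cis to the dienyl group on the new quaternary carbons C4 and C5.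

Step 8
Reactants: 21 methyl (1R,3aR,4R,5S,7aS)-3-ethyl-1,4,5,7-tetramethyl-5-[(1E,3E)-4-phenylbuta-1,3-dien-1-yl]-3a,4,5,7a-tetrahydro-1H-indene-4-carboxylate
Product: 22 (1R,3aR,4R,5S,7aS)-3-ethyl-1,4,5,7-tetramethyl-5-[(1E,3E)-4-phenylbuta-1,3-dien-1-yl]-3a,4,5,7a-tetrahydro-1H-indene-4-carboxylic acid (22-nor-zyggomphic acid B)
Conditions: NaSEt (6 equiv), DMF, 90 °C, argon; then 1 M HCl
Reagents that add atoms: none
Why: Thiolate demethylation (SN2 at the ester methyl, BAl2 mechanism) frees the acid without any attack at the carbonyl, which is shielded by the quaternary C4 and its quaternary neighbour C5, and no stereocentre is touched.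

## Compound list

1 | prop-2-yn-1-ol (propargyl alcohol) | C#CCO | starting material
2 | ethylmagnesium bromide | CC[Mg]Br | starting material
3 | 4-ethyl-5H-1,2-oxamagnesole (cyclic alkenylmagnesium alkoxide, Mg on the alkene terminus cis to CH2O) | CCC1=C[Mg]OC1 | intermediate
4 | (Z)-2-ethyl-3-iodoprop-2-en-1-ol | OC/C(CC)=C\I | intermediate
5 | methyl 2-(triphenylphosphoranylidene)propanoate | COC(=O)C(C)=P(c1ccccc1)(c1ccccc1)c1ccccc1 | starting material
6 | (Z)-2-ethyl-3-iodoprop-2-enal | O=C/C(CC)=C\I | intermediate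
7 | methyl (2E,4Z)-4-ethyl-5-iodo-2-methylpenta-2,4-dienoate | COC(=O)/C(C)=C/C(CC)=C\I | intermediate
8 | pent-3-yn-2-ol (racemic) | CC#CC(C)O | starting material
9 | 4-bromopent-2-yne (racemic) | CC#CC(C)Br | intermediate
10 | chloro[(1Z,3E)-2-ethyl-5-methoxy-4-methyl-5-oxopenta-1,3-dien-1-yl]magnesium | COC(=O)/C(C)=C/C(CC)=C\[Mg]Cl | intermediate
11 | chloro[(1Z,3E)-2-ethyl-5-methoxy-4-methyl-5-oxopenta-1,3-dien-1-yl]zinc | COC(=O)/C(C)=C/C(CC)=C\[Zn]Cl | intermediate
12 | methyl (2E,4Z,6R)-4-ethyl-2,6-dimethylnona-2,4-dien-7-ynoate | COC(=O)/C(C)=C/C(CC)=C\[C@@H](C)C#CC | intermediate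
13 | (3E,5E)-6-phenylhexa-3,5-dien-2-one (cinnamylideneacetone) | CC(=O)/C=C/C=C/c1ccccc1 | starting material
14 | diethyl (3E,5E)-6-phenylhexa-1,3,5-trien-2-yl phosphate | C=C(OP(=O)(OCC)OCC)/C=C/C=C/c1ccccc1 | intermediate
15 | [(1E,3E)-hexa-1,3-dien-5-yn-1-yl]benzene | C#C/C=C/C=C/c1ccccc1 | intermediate
16 | dimethyl[(1E,3E,5E)-2-methyl-6-phenylhexa-1,3,5-trien-1-yl]alumane | C[Al](C)/C=C(C)/C=C/C=C/c1ccccc1 | intermediate
17 | [(1E,3E,5E)-6-iodo-5-methylhexa-1,3,5-trien-1-yl]benzene | I/C=C(C)/C=C/C=C/c1ccccc1 | intermediate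
18 | methyl (2E,4Z,6R,7E)-8-[chlorobis(cyclopentadienyl)zirconio]-4-ethyl-2,6-dimethylnona-2,4,7-trienoate | COC(=O)/C(C)=C/C(CC)=C\[C@@H](C)/C=C(C)/[Zr](Cl)(C1C=CC=C1)C1C=CC=C1 | intermediate
19 | methyl (2E,4Z,6R,7E)-8-(chlorozincio)-4-ethyl-2,6-dimethylnona-2,4,7-trienoate | COC(=O)/C(C)=C/C(CC)=C\[C@@H](C)/C=C(C)/[Zn]Cl | intermediate
20 | methyl (2E,4Z,6S,7E,9E,11E,13E)-4-ethyl-2,6,8,10-tetramethyl-14-phenyltetradeca-2,4,7,9,11,13-hexaenoate | COC(=O)/C(C)=C/C(CC)=C\[C@@H](C)/C=C(C)/C=C(C)/C=C/C=C/c1ccccc1 | intermediate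
21 | methyl (1R,3aR,4R,5S,7aS)-3-ethyl-1,4,5,7-tetramethyl-5-[(1E,3E)-4-phenylbuta-1,3-dien-1-yl]-3a,4,5,7a-tetrahydro-1H-indene-4-carboxylate (trans ring fusion) | CCC1=C[C@@H](C)[C@@H]2C(C)=C[C@](C)(/C=C/C=C/c3ccccc3)[C@](C)(C(=O)OC)[C@@H]12 | intermediate
22 | (1R,3aR,4R,5S,7aS)-3-ethyl-1,4,5,7-tetramethyl-5-[(1E,3E)-4-phenylbuta-1,3-dien-1-yl]-3a,4,5,7a-tetrahydro-1H-indene-4-carboxylic acid (22-nor-zyggomphic acid B) | CCC1=C[C@@H](C)[C@@H]2C(C)=C[C@](C)(/C=C/C=C/c3ccccc3)[C@](C)(C(=O)O)[C@@H]12 | target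

## Step count and risks

Total step count: 8. Longest linear sequence: 5 steps (steps 1, 2, 4, 7, 8, from propargyl alcohol).

Steps most likely to fail:

**Step 4 (stereoconvergent alkenyl–propargyl coupling).** It is an untested extension, and the 2-iodopropane left from the exchange could compete as an electrophile. The fallback sets out from 7 and comes back to the route at 20, and so at 21. Miyaura borylation of 7 (B2pin2, PdCl2(dppf), KOAc, dioxane, 80 °C) gives the boronate methyl (2E,4Z)-4-ethyl-2-methyl-5-(4,4,5,5-tetramethyl-1,3,2-dioxaborolan-2-yl)penta-2,4-dienoate F1. Commercial (E)-but-2-en-1-ol is converted (ClP(O)(OEt)2, pyridine) into (E)-but-2-en-1-yl diethyl phosphate F2. A copper/chiral N-heterocyclic carbene catalysed enantioselective SN2′ allylic substitution of F2 by F1 (CuCl, chiral imidazolinium salt, NaOMe, THF) then sets C6 and gives the skipped triene methyl (2E,4Z,6S)-4-ethyl-2,6-dimethylocta-2,4,7-trienoate F3. Cross-metathesis of its terminal vinyl group with isopropenylboronic acid pinacol ester (second-generation Hoveyda–Grubbs catalyst, CH2Cl2, 40 °C) gives the C8 boronate methyl (2E,4Z,6S,7Z)-4-ethyl-2,6-dimethyl-8-(4,4,5,5-tetramethyl-1,3,2-dioxaborolan-2-yl)nona-2,4,7-trienoate F4. Suzuki coupling of F4 with 17 (Pd(PPh3)4, aqueous K3PO4, THF, rt) gives 20, which is warmed as in step 7 to 21.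

**Step 7 (hydrozirconation/Negishi/Diels–Alder in one flask).** The risks are the regioselectivity of hydrozirconation next to an ester, and the rate and endo/exo ratio of a cycloaddition that joins two fully substituted carbons. The fallback sets out from 12 and comes back at 22. Reduction with i-Bu2AlH (CH2Cl2, −78 °C) gives the dienynol (2E,4Z,6R)-4-ethyl-2,6-dimethylnona-2,4-dien-7-yn-1-ol F5. Hydrozirconation (Cp2Zr(H)Cl, 2.3 equiv), ZnCl2 and Pd(PPh3)4 coupling with 17 gives the hexaenol (2E,4Z,6S,7E,9E,11E,13E)-4-ethyl-2,6,8,10-tetramethyl-14-phenyltetradeca-2,4,7,9,11,13-hexaen-1-ol F6. F6 has no activated dienophile, so it does not cyclise and can be purified free of the hydrozirconation regioisomer. MnO2 then gives the hexaenal (2E,4Z,6S,7E,9E,11E,13E)-4-ethyl-2,6,8,10-tetramethyl-14-phenyltetradeca-2,4,7,9,11,13-hexaenal F7. Its more reactive enal dienophile cyclises at or below room temperature (Me2AlCl, CH2Cl2, −78 °C if needed) to the bicyclic aldehyde (1R,3aR,4R,5S,7aS)-3-ethyl-1,4,5,7-tetramethyl-5-[(1E,3E)-4-phenylbuta-1,3-dien-1-yl]-3a,4,5,7a-tetrahydro-1H-indene-4-carbaldehyde F8. Pinnick oxidation (NaClO2, NaH2PO4, 2-methylbut-2-ene, t-BuOH/H2O) gives 22, so no ester has to be cleaved.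

**Step 8 (cleavage of the very hindered methyl ester).** The thiolate may be slow or may attack the phenyldiene. The fallback sets out from 21 and comes back at 22 by a reduction–oxidation detour. LiAlH4 (THF, reflux) gives the neopentyl-type alcohol [(1R,3aR,4R,5S,7aS)-3-ethyl-1,4,5,7-tetramethyl-5-[(1E,3E)-4-phenylbuta-1,3-dien-1-yl]-3a,4,5,7a-tetrahydro-1H-inden-4-yl]methanol F9. Dess–Martin periodinane oxidises it to the bicyclic aldehyde F8 named above, and Pinnick oxidation gives 22.

Further compounds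
F1 | step 4 | methyl (2E,4Z)-4-ethyl-2-methyl-5-(4,4,5,5-tetramethyl-1,3,2-dioxaborolan-2-yl)penta-2,4-dienoate | COC(=O)/C(C)=C/C(CC)=C\B1OC(C)(C)C(C)(C)O1
F2 | step 4 | (E)-but-2-en-1-yl diethyl phosphate | C/C=C/COP(=O)(OCC)OCC
F3 | step 4 | methyl (2E,4Z,6S)-4-ethyl-2,6-dimethylocta-2,4,7-trienoate | COC(=O)/C(C)=C/C(CC)=C\[C@@H](C)C=C
F4 | step 4 | methyl (2E,4Z,6S,7Z)-4-ethyl-2,6-dimethyl-8-(4,4,5,5-tetramethyl-1,3,2-dioxaborolan-2-yl)nona-2,4,7-trienoate | COC(=O)/C(C)=C/C(CC)=C\[C@@H](C)/C=C(C)/B1OC(C)(C)C(C)(C)O1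
F5 | step 7 | (2E,4Z,6R)-4-ethyl-2,6-dimethylnona-2,4-dien-7-yn-1-ol | OC/C(C)=C/C(CC)=C\[C@@H](C)C#CC
F6 | step 7 | (2E,4Z,6S,7E,9E,11E,13E)-4-ethyl-2,6,8,10-tetramethyl-14-phenyltetradeca-2,4,7,9,11,13-hexaen-1-ol | OC/C(C)=C/C(CC)=C\[C@@H](C)/C=C(C)/C=C(C)/C=C/C=C/c1ccccc1
F7 | step 7 | (2E,4Z,6S,7E,9E,11E,13E)-4-ethyl-2,6,8,10-tetramethyl-14-phenyltetradeca-2,4,7,9,11,13-hexaenal | O=C/C(C)=C/C(CC)=C\[C@@H](C)/C=C(C)/C=C(C)/C=C/C=C/c1ccccc1
F8 | step 7 | (1R,3aR,4R,5S,7aS)-3-ethyl-1,4,5,7-tetramethyl-5-[(1E,3E)-4-phenylbuta-1,3-dien-1-yl]-3a,4,5,7a-tetrahydro-1H-indene-4-carbaldehyde | CCC1=C[C@@H](C)[C@@H]2C(C)=C[C@](C)(/C=C/C=C/c3ccccc3)[C@](C)(C=O)[C@@H]12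
F9 | step 8 | [(1R,3aR,4R,5S,7aS)-3-ethyl-1,4,5,7-tetramethyl-5-[(1E,3E)-4-phenylbuta-1,3-dien-1-yl]-3a,4,5,7a-tetrahydro-1H-inden-4-yl]methanol | CCC1=C[C@@H](C)[C@@H]2C(C)=C[C@](C)(/C=C/C=C/c3ccccc3)[C@](C)(CO)[C@@H]12
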